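## Retrosynthetic overview

1. Target 24 ← Stille coupling at C6–I ← cobalt-catalysed Markovnikov hydrosilylperoxidation of an isopropenyl group ← C6 iodination directed by the free 5-OH; the peroxide is made before the second alkene exists.
2. Oxepinoflavone 16 ← one Pd/norbornene operation that forms both C3–CH2 and C2–C1': 2-iodochromone 6 (rings A and C) + bromide/boronate 15 (ring B plus the three-carbon chain with the stereocentre).
3. Enabling feature: in ring C, C2 (between O1 and C3) carries the iodine and C3–H is its only neighbouring C–H, the ipso/ortho pair of a Catellani manifold. Ring D is these two atoms plus the five-atom unit CH2–CH–O–C2'–C1', so its closure is a formal (5+2) annulation.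
4. 15 ← Mitsunobu inversion of methyl (R)-glycerate derivative 10 with bromophenol 8, then MeMgBr, Miyaura borylation, Appel; 6 ← enaminone chromone synthesis, MOM protection, C2 zincation/iodination.
5. Ring order: A (purchased) → C (step 1) → B (purchased, joined in step 11) → D (oxepine, step 11).

Key step: step 11

Assumption: the target stereocentre is read from the SMILES as (S); flavone numbering (O1, C2, C3, C4, ring B primed) is used for all tetracyclic compounds, and compounds 1, 7, 9 and 21 are taken as purchased.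

## Route

Step 1
Reactants: 1 1-(2,6-dihydroxy-4-methoxyphenyl)ethan-1-one
Product: 3 5-hydroxy-7-methoxy-4H-chromen-4-one, via enaminone 2 (not isolated)
Conditions: DMF-DMA, toluene, 95 °C; then conc. HCl, CH2Cl2, 40 °C
Reagents that add atoms: N,N-dimethylformamide dimethyl acetal, COC(OC)N(C)C
Why: Condensation at the acetyl CH3 gives the enaminone, which should cyclise under acid with loss of dimethylamine (enaminone chromone synthesis); the two hydroxyls of 1 are equivalent, so only one chromone can form.

Step 2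
Reactants: 3 5-hydroxy-7-methoxy-4H-chromen-4-one
Product: 4 7-methoxy-5-(methoxymethoxy)-4H-chromen-4-one
Conditions: NaH, MOMCl, DMF, 0 → 23 °C
Reagents that add atoms: chloromethyl methyl ether, COCCl
Why: Williamson-type O-alkylation of the single, chelated phenol after irreversible deprotonation; the acetal masks the acidic OH for the metalation and the basic key step.

Step 3
Reactants: 4 7-methoxy-5-(methoxymethoxy)-4H-chromen-4-one
Product: 6 2-iodo-7-methoxy-5-(methoxymethoxy)-4H-chromen-4-one, via chromon-2-ylzinc chloride 5 (not isolated)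
Conditions: TMPZnCl·LiCl (1.3 equiv), THF, −30 → 0 °C; then I2, THF, 0 °C
Reagents that add atoms: iodine, II
Why: Deprotonative zincation of chromones with TMP-zinc amide bases takes place at the most acidic C2–H next to the ring oxygen, and iodolysis of the C–Zn bond should give the 2-iodide.

Step 4
Reactants: 7 4-bromobenzene-1,3-diol
Product: 8 2-bromo-5-[(triisopropylsilyl)oxy]phenol
Conditions: TIPSCl (1.0 equiv), imidazole, DMF, 0 °C
Reagents that add atoms: triisopropylsilyl chloride, CC(C)[Si](Cl)(C(C)C)C(C)C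
Why: Regioselective silylation; the bulky silyl chloride should react at the unhindered hydroxyl para to bromine and leave the hydroxyl flanked by bromine free.

Step 5
Reactants: 9 methyl (R)-2,3-dihydroxypropanoate
Product: 10 methyl (R)-3-[(tert-butyldimethylsilyl)oxy]-2-hydroxypropanoate
Conditions: TBSCl, imidazole, CH2Cl2, 0 °C
Reagents that add atoms: tert-butyldimethylsilyl chloride, CC(C)(C)[Si](C)(C)Cl
Why: Selective silylation of the primary over the secondary, ester-deactivated hydroxyl.

Step 6
Reactants: 10 methyl (R)-3-[(tert-butyldimethylsilyl)oxy]-2-hydroxypropanoate; 8 2-bromo-5-[(triisopropylsilyl)oxy]phenol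
Product: 11 methyl (S)-2-{2-bromo-5-[(triisopropylsilyl)oxy]phenoxy}-3-[(tert-butyldimethylsilyl)oxy]propanoate
Conditions: PPh3, DIAD, toluene, 0 → 23 °C
Reagents that add atoms: none
Why: Mitsunobu etherification of an α-hydroxy ester with an acidic phenol proceeds by SN2 with clean inversion, which sets the only stereocentre of the route (R alcohol → S aryl ether).

Step 7
Reactants: 11 methyl (S)-2-{2-bromo-5-[(triisopropylsilyl)oxy]phenoxy}-3-[(tert-butyldimethylsilyl)oxy]propanoate
Product: 12 (S)-3-{2-bromo-5-[(triisopropylsilyl)oxy]phenoxy}-4-[(tert-butyldimethylsilyl)oxy]-2-methylbutan-2-ol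
Conditions: MeMgBr (3 equiv), THF, −20 → 0 °C; aq. NH4Cl
Reagents that add atoms: methylmagnesium bromide, C[Mg]Br
Why: Double Grignard addition to the ester gives the dimethyl carbinol; the aryl bromide and both silyl ethers are inert at this temperature and fast addition should outrun enolisation, so the stereocentre is kept.

Step 8
Reactants: 12 (S)-3-{2-bromo-5-[(triisopropylsilyl)oxy]phenoxy}-4-[(tert-butyldimethylsilyl)oxy]-2-methylbutan-2-ol
Product: 13 (S)-4-[(tert-butyldimethylsilyl)oxy]-2-methyl-3-{2-(4,4,5,5-tetramethyl-1,3,2-dioxaborolan-2-yl)-5-[(triisopropylsilyl)oxy]phenoxy}butan-2-ol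
Conditions: B2pin2, Pd(dppf)Cl2 (5 mol%), KOAc, 1,4-dioxane, 90 °C
Reagents that add atoms: bis(pinacolato)diboron, CC1(C)OB(OC1(C)C)B1OC(C)(C)C(C)(C)O1
Why: Miyaura borylation of the aryl bromide fixes boron at the future C1'; acetate is too weak a base to disturb the silyl ethers or the free carbinol.

Step 9
Reactants: 13 (S)-4-[(tert-butyldimethylsilyl)oxy]-2-methyl-3-{2-(4,4,5,5-tetramethyl-1,3,2-dioxaborolan-2-yl)-5-[(triisopropylsilyl)oxy]phenoxy}butan-2-ol
Product: 14 (S)-3-methyl-2-{2-(4,4,5,5-tetramethyl-1,3,2-dioxaborolan-2-yl)-5-[(triisopropylsilyl)oxy]phenoxy}butane-1,3-diol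
Conditions: CSA (10 mol%), MeOH/CH2Cl2, 0 °C
Reagents that add atoms: none
Why: Acid-catalysed methanolysis cleaves the primary alkyl TBS ether, while the aryl TIPS ether (acid-stable) and the pinacol boronate should survive.

Step 10
Reactants: 14 (S)-3-methyl-2-{2-(4,4,5,5-tetramethyl-1,3,2-dioxaborolan-2-yl)-5-[(triisopropylsilyl)oxy]phenoxy}butane-1,3-diol
Product: 15 (R)-4-bromo-2-methyl-3-{2-(4,4,5,5-tetramethyl-1,3,2-dioxaborolan-2-yl)-5-[(triisopropylsilyl)oxy]phenoxy}butan-2-ol
Conditions: CBr4, PPh3, CH2Cl2, 0 °C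
Reagents that add atoms: carbon tetrabromide, BrC(Br)(Br)Br
Why: Appel bromination takes the primary hydroxyl and leaves the hindered tertiary one; the stereocentre is not involved and the descriptor changes to R only through the CIP rank of CH2Br.

Step 11
Reactants: 6 2-iodo-7-methoxy-5-(methoxymethoxy)-4H-chromen-4-one; 15 (R)-4-bromo-2-methyl-3-{2-(4,4,5,5-tetramethyl-1,3,2-dioxaborolan-2-yl)-5-[(triisopropylsilyl)oxy]phenoxy}butan-2-ol
Product: 16 (S)-7-methoxy-5-(methoxymethoxy)-4'-[(triisopropylsilyl)oxy]flavone with a C3–CH2–CH[C(CH3)2OH]–O–C2' bridge (oxepine ring D; the CH on oxygen is the S centre)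
Conditions: Pd(OAc)2 (10 mol%), P(2-furyl)3 (22 mol%), norbornene (2 equiv), K2CO3 (4 equiv), DME/H2O (20:1), 85 °C
Reagents that add atoms: none
Why: Proposed new method: zerovalent palladium inserts into the C2–I bond of 6, norbornene carbopalladation and C3–H palladation give a five-membered palladacycle, and its SN2-type oxidative addition to the primary C–Br bond of 15 (tetravalent palladium) followed by C(sp2)–C(sp3) reductive elimination forges C3–CH2; norbornene is then expelled by β-carbon elimination and the chromon-2-yl palladium species is intercepted by the tethered aryl boronate (transmetalation, reductive elimination), which forges C2–C1'. The closest known reaction type is the Catellani ortho-alkylation/ipso-Suzuki termination of aryl iodides, which has also been run on β-iodo enone-type heterocycles (4-iodo-2-quinolones, 4-iodo-2-pyridones) and with bifunctional alkyl halides for ring annulation; new here are the 2-iodochromone and a single reagent that carries both the alkyl bromide and the boronate. The oxepine (ring D) closes in the second event, a seven-membered ring formed by C(sp2)–C(sp2) reductive elimination from an eight-membered diorganopalladium chelate, so the whole is a formal (5+2) annulation of C2=C3 with the five-atom unit CH2–CH–O–C2'–C1'. No stereocentre is created: the carbinol-bearing carbon of 15 lies one atom away from the reacting CH2 and is carried through unchanged, its descriptor turning from R to S only because CH2Br becomes CH2–C3. The step needs alkylation to precede biaryl coupling, which fast norbornene insertion and slow transmetalation of the hindered ortho-alkoxy pinacol boronate should secure, and it needs single alkylation, which is secured because ring oxygen O1 leaves C3–H as the only C–H next to C2; the site of arylation is fixed by the boron atom.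

Step 12
Reactants: 16 (S)-7-methoxy-5-(methoxymethoxy)-4'-[(triisopropylsilyl)oxy]flavone with the C3–CH2–CH[C(CH3)2OH]–O–C2' bridge
Product: 17 (S)-5-hydroxy-7-methoxy-4'-[(triisopropylsilyl)oxy]flavone with the C3–CH2–CH[C(CH3)2OH]–O–C2' bridge
Conditions: HCl (0.5 M), MeOH/THF, 40 °C
Reagents that add atoms: none
Why: Acetal methanolysis; the peri MOM ether next to the carbonyl is the only acetal and is very labile, while the aryl TIPS ether and the tertiary alcohol should tolerate dilute acid.

Step 13
Reactants: 17 (S)-5-hydroxy-7-methoxy-4'-[(triisopropylsilyl)oxy]flavone with the C3–CH2–CH[C(CH3)2OH]–O–C2' bridge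
Product: 18 (S)-5-hydroxy-6-iodo-7-methoxy-4'-[(triisopropylsilyl)oxy]flavone with the C3–CH2–CH[C(CH3)2OH]–O–C2' bridge
Conditions: BnMe3N·ICl2 (1.05 equiv), CaCO3, CH2Cl2/MeOH (5:2), 23 °C
Reagents that add atoms: benzyltrimethylammonium dichloroiodate, C[N+](C)(C)Cc1ccccc1.Cl[I-]Cl
Why: Electrophilic iodination by dichloroiodate is directed ortho to a free phenol, a selectivity known for 5-hydroxy-7-alkoxyflavones (C6); ring B carries only ether and silyl ether donors, which need Lewis acid activation with this reagent.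

Step 14
Reactants: 18 (S)-5-hydroxy-6-iodo-7-methoxy-4'-[(triisopropylsilyl)oxy]flavone with the C3–CH2–CH[C(CH3)2OH]–O–C2' bridge
Product: 19 (S)-5-hydroxy-6-iodo-7-methoxy-4'-[(triisopropylsilyl)oxy]flavone with a C3–CH2–CH[C(CH3)=CH2]–O–C2' bridge
Conditions: Burgess reagent (3 equiv), toluene, 60 °C
Reagents that add atoms: none
Why: Burgess dehydration is a syn elimination of the tertiary sulfamate; six methyl hydrogens against one hindered, oxygen-deactivated methine hydrogen should favour the isopropenyl group, as in related 2-(2-hydroxypropan-2-yl) cyclic aryl ethers.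

Step 15
Reactants: 19 (S)-5-hydroxy-6-iodo-7-methoxy-4'-[(triisopropylsilyl)oxy]flavone with the C3–CH2–CH[C(CH3)=CH2]–O–C2' bridge
Product: 20 (S)-5-hydroxy-6-iodo-7-methoxy-4'-[(triisopropylsilyl)oxy]flavone with a C3–CH2–CH[C(CH3)2OOSiEt3]–O–C2' bridge
Conditions: Co(thd)2 (divalent cobalt, 10 mol%), Et3SiH (3 equiv), O2 (1 atm), 1,2-dichloroethane, 23 °C
Reagents that add atoms: dioxygen, O=O; triethylsilane, CC[SiH](CC)CC
Why: Mukaiyama–Isayama hydrosilylperoxidation: hydrogen-atom transfer to the terminal CH2 gives the tertiary radical, which is trapped by O2 and silylated (Markovnikov); the isopropenyl group is the only reactive alkene because the C2=C3 bond is tetrasubstituted and electron-poor.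

Step 16
Reactants: 21 3-methylbut-1-yne
Product: 22 (E)-tributyl(3-methylbut-1-en-1-yl)stannane
Conditions: Bu3SnH, Pd2(dba)3 (0.5 mol%), Cy3P·HBF4 (2 mol%), i-Pr2NEt (4 mol%), CH2Cl2, 0 °C
Reagents that add atoms: tributyltin hydride, CCCC[SnH](CCCC)CCCC
Why: Palladium-catalysed hydrostannation is a syn addition that gives the E alkenylstannane; the bulky phosphine and the branched alkyne substituent should direct tin to the terminal carbon.

Step 17
Reactants: 20 (S)-5-hydroxy-6-iodo-7-methoxy-4'-[(triisopropylsilyl)oxy]flavone with the C3–CH2–CH[C(CH3)2OOSiEt3]–O–C2' bridge; 22 (E)-tributyl(3-methylbut-1-en-1-yl)stannane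
Product: 23 (S)-5-hydroxy-7-methoxy-6-[(E)-3-methylbut-1-en-1-yl]-4'-[(triisopropylsilyl)oxy]flavone with the C3–CH2–CH[C(CH3)2OOSiEt3]–O–C2' bridge
Conditions: Pd2(dba)3 (5 mol%), AsPh3 (20 mol%), DMF, 45 °C
Reagents that add atoms: none
Why: Stille coupling transfers the alkenyl group with retention of the E geometry; the conditions are neutral and free of base, fluoride and phosphine, which should keep the silyl peroxide and the aryl silyl ether intact.

Step 18
Reactants: 23 (S)-5-hydroxy-7-methoxy-6-[(E)-3-methylbut-1-en-1-yl]-4'-[(triisopropylsilyl)oxy]flavone with the C3–CH2–CH[C(CH3)2OOSiEt3]–O–C2' bridge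
Product: 24 target CNP0171472.1, (S)-5,4'-dihydroxy-7-methoxy-6-[(E)-3-methylbut-1-en-1-yl]flavone with a C3–CH2–CH[C(CH3)2OOH]–O–C2' bridge
Conditions: HF·pyridine, pyridine/THF, 0 → 23 °C
Reagents that add atoms: none
Why: Fluoride-mediated cleavage of both O–Si bonds (peroxide O–Si and aryl O–Si) in a non-reducing, buffered medium should release the hydroperoxide and the phenol without touching the O–O bond or the styrene.

## Compound list

1 | 1-(2,6-dihydroxy-4-methoxyphenyl)ethan-1-one | CC(=O)c1c(O)cc(OC)cc1O | starting material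
2 | (E)-3-(dimethylamino)-1-(2,6-dihydroxy-4-methoxyphenyl)prop-2-en-1-one (enaminone) | CN(C)/C=C/C(=O)c1c(O)cc(OC)cc1O | intermediate (not isolated)
3 | 5-hydroxy-7-methoxy-4H-chromen-4-one | COc1cc(O)c2c(c1)occc2=O | intermediate
4 | 7-methoxy-5-(methoxymethoxy)-4H-chromen-4-one | COCOc1cc(OC)cc2occc(=O)c12 | intermediate
5 | [7-methoxy-5-(methoxymethoxy)-4-oxo-4H-chromen-2-yl]zinc chloride (LiCl complex) | COCOc1cc(OC)cc2oc([Zn]Cl)cc(=O)c12 | intermediate (not isolated)
6 | 2-iodo-7-methoxy-5-(methoxymethoxy)-4H-chromen-4-one | COCOc1cc(OC)cc2oc(I)cc(=O)c12 | intermediate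
7 | 4-bromobenzene-1,3-diol | Oc1ccc(Br)c(O)c1 | starting material
8 | 2-bromo-5-[(triisopropylsilyl)oxy]phenol | Oc1cc(O[Si](C(C)C)(C(C)C)C(C)C)ccc1Br | intermediate
9 | methyl (R)-2,3-dihydroxypropanoate | COC(=O)[C@H](O)CO | starting material
10 | methyl (R)-3-[(tert-butyldimethylsilyl)oxy]-2-hydroxypropanoate | COC(=O)[C@H](O)CO[Si](C)(C)C(C)(C)C | intermediate
11 | methyl (S)-2-{2-bromo-5-[(triisopropylsilyl)oxy]phenoxy}-3-[(tert-butyldimethylsilyl)oxy]propanoate | CC(C)(C)[Si](C)(C)OC[C@@H](C(=O)OC)Oc1cc(O[Si](C(C)C)(C(C)C)C(C)C)ccc1Br | intermediate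
12 | (S)-3-{2-bromo-5-[(triisopropylsilyl)oxy]phenoxy}-4-[(tert-butyldimethylsilyl)oxy]-2-methylbutan-2-ol | CC(C)(C)[Si](C)(C)OC[C@@H](C(C)(C)O)Oc1cc(O[Si](C(C)C)(C(C)C)C(C)C)ccc1Br | intermediate
13 | (S)-4-[(tert-butyldimethylsilyl)oxy]-2-methyl-3-{2-(4,4,5,5-tetramethyl-1,3,2-dioxaborolan-2-yl)-5-[(triisopropylsilyl)oxy]phenoxy}butan-2-ol | CC(C)(C)[Si](C)(C)OC[C@@H](C(C)(C)O)Oc1cc(O[Si](C(C)C)(C(C)C)C(C)C)ccc1B1OC(C)(C)C(C)(C)O1 | intermediate
14 | (S)-3-methyl-2-{2-(4,4,5,5-tetramethyl-1,3,2-dioxaborolan-2-yl)-5-[(triisopropylsilyl)oxy]phenoxy}butane-1,3-diol | OC[C@@H](C(C)(C)O)Oc1cc(O[Si](C(C)C)(C(C)C)C(C)C)ccc1B1OC(C)(C)C(C)(C)O1 | intermediate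
15 | (R)-4-bromo-2-methyl-3-{2-(4,4,5,5-tetramethyl-1,3,2-dioxaborolan-2-yl)-5-[(triisopropylsilyl)oxy]phenoxy}butan-2-ol | BrC[C@@H](C(C)(C)O)Oc1cc(O[Si](C(C)C)(C(C)C)C(C)C)ccc1B1OC(C)(C)C(C)(C)O1 | intermediate
16 | (S)-7-methoxy-5-(methoxymethoxy)-4'-[(triisopropylsilyl)oxy]flavone with C3–CH2–CH[C(CH3)2OH]–O–C2' bridge | COCOc1cc(OC)cc2oc3c(c(=O)c12)C[C@@H](C(C)(C)O)Oc1cc(O[Si](C(C)C)(C(C)C)C(C)C)ccc1-3 | intermediate
17 | (S)-5-hydroxy-7-methoxy-4'-[(triisopropylsilyl)oxy]flavone with C3–CH2–CH[C(CH3)2OH]–O–C2' bridge | COc1cc2oc3c(c(=O)c2c(O)c1)C[C@@H](C(C)(C)O)Oc1cc(O[Si](C(C)C)(C(C)C)C(C)C)ccc1-3 | intermediate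
18 | (S)-5-hydroxy-6-iodo-7-methoxy-4'-[(triisopropylsilyl)oxy]flavone with C3–CH2–CH[C(CH3)2OH]–O–C2' bridge | COc1cc2oc3c(c(=O)c2c(O)c1I)C[C@@H](C(C)(C)O)Oc1cc(O[Si](C(C)C)(C(C)C)C(C)C)ccc1-3 | intermediate
19 | (S)-5-hydroxy-6-iodo-7-methoxy-4'-[(triisopropylsilyl)oxy]flavone with C3–CH2–CH[C(CH3)=CH2]–O–C2' bridge | COc1cc2oc3c(c(=O)c2c(O)c1I)C[C@@H](C(C)=C)Oc1cc(O[Si](C(C)C)(C(C)C)C(C)C)ccc1-3 | intermediate
20 | (S)-5-hydroxy-6-iodo-7-methoxy-4'-[(triisopropylsilyl)oxy]flavone with C3–CH2–CH[C(CH3)2OOSiEt3]–O–C2' bridge | COc1cc2oc3c(c(=O)c2c(O)c1I)C[C@@H](C(C)(C)OO[Si](CC)(CC)CC)Oc1cc(O[Si](C(C)C)(C(C)C)C(C)C)ccc1-3 | intermediate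
21 | 3-methylbut-1-yne | CC(C)C#C | starting material
22 | (E)-tributyl(3-methylbut-1-en-1-yl)stannane | CCCC[Sn](CCCC)(CCCC)/C=C/C(C)C | intermediate
23 | (S)-5-hydroxy-7-methoxy-6-[(E)-3-methylbut-1-en-1-yl]-4'-[(triisopropylsilyl)oxy]flavone with C3–CH2–CH[C(CH3)2OOSiEt3]–O–C2' bridge | COc1cc2oc3c(c(=O)c2c(O)c1/C=C/C(C)C)C[C@@H](C(C)(C)OO[Si](CC)(CC)CC)Oc1cc(O[Si](C(C)C)(C(C)C)C(C)C)ccc1-3 | intermediate
24 | CNP0171472.1, (S)-5,4'-dihydroxy-7-methoxy-6-[(E)-3-methylbut-1-en-1-yl]flavone with C3–CH2–CH[C(CH3)2OOH]–O–C2' bridge | COc1cc2oc3c(c(=O)c2c(O)c1/C=C/C(C)C)C[C@@H](C(C)(C)OO)Oc1cc(O)ccc1-3 | target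

## Step count and risks

Total step count: 18. Longest linear sequence: 13 steps (steps 5–15, 17 and 18, from 9).

Steps most likely to fail:

1. Step 11 (Proposed new method). What may go wrong:
   - transmetalation of the boronate before norbornene insertion and C3–H alkylation (premature biaryl coupling);
   - sluggish SN2-type oxidative addition of the β-branched bromide;
   - reluctant norbornene extrusion, because only one carbon flanks C2;
   - capture of the C2–palladium species by the free carbinol oxygen;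
   - hydrolysis of the C2–I bond by aqueous base.

   Fallback (known chemistry), setting out from 6 and 15 and coming back at 16: the two bonds are made in two separate operations. A plain Suzuki–Miyaura coupling without norbornene (Pd(dppf)Cl2, K3PO4, 1,4-dioxane/H2O, 60 °C) joins C2 to C1' and should give (R)-2-{2-[(1-bromo-3-hydroxy-3-methylbutan-2-yl)oxy]-4-[(triisopropylsilyl)oxy]phenyl}-7-methoxy-5-(methoxymethoxy)-4H-chromen-4-one F1. Treatment with LDA (2.2 equiv, THF, −78 → 0 °C; the first equivalent is taken by the carbinol) lithiates C3, the known site of flavone metalation, and the vinyl-lithium should close the oxepine by 7-exo-tet displacement of bromide to give 16. F1 is also the product of the premature-coupling failure mode, so material lost in that way is recovered by the same second operation.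

2. Step 17. What may go wrong: reductive cleavage of the O–O bond by zerovalent palladium or the arsine, and slow transmetalation at the doubly ortho-substituted aryl iodide with competing protodeiodination. Fallback, setting out from 18 and 22 and coming back at 23: the order of events is changed so that no peroxide is present during the cross-coupling. Stille coupling of 18 with 22 (Pd2(dba)3, AsPh3, DMF, 60 °C) should give the side-chain carbinol (S)-5-hydroxy-7-methoxy-6-[(E)-3-methylbut-1-en-1-yl]-4'-[(triisopropylsilyl)oxy]flavone with the C3–CH2–CH[C(CH3)2OH]–O–C2' bridge F2. Burgess dehydration (toluene, 60 °C) then gives the corresponding isopropenyl compound F3. Cobalt-catalysed hydrosilylperoxidation (Co(thd)2, Et3SiH in slight excess only, O2, 23 °C, stopped before full conversion) should address the 1,1-disubstituted alkene ahead of the conjugated 1,2-disubstituted one, which is flanked by two ortho substituents and carries a branched β-carbon, and give 23.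

3. Step 13. What may go wrong: iodination at C8 or on ring B instead of C6, or double iodination. Fallback, setting out from 16 and coming back at 18: the halogen is placed by deprotonation instead of electrophilic substitution. Directed ortho-magnesiation of 16 with TMPMgCl·LiCl (2.2 equiv, THF, 0 °C; one equivalent is taken by the carbinol) should occur at C6, the position flanked by the chelating OMOM and the OMe group. Iodolysis (I2, 0 °C) gives (S)-6-iodo-7-methoxy-5-(methoxymethoxy)-4'-[(triisopropylsilyl)oxy]flavone with the C3–CH2–CH[C(CH3)2OH]–O–C2' bridge F4, and acetal methanolysis as in step 12 (HCl, MeOH/THF, 40 °C) then gives 18.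

Further compounds
F1 | step 11 | (R)-2-{2-[(1-bromo-3-hydroxy-3-methylbutan-2-yl)oxy]-4-[(triisopropylsilyl)oxy]phenyl}-7-methoxy-5-(methoxymethoxy)-4H-chromen-4-one | BrC[C@@H](C(C)(C)O)Oc1cc(O[Si](C(C)C)(C(C)C)C(C)C)ccc1-c1cc(=O)c2c(OCOC)cc(OC)cc2o1
F2 | step 17 | (S)-5-hydroxy-7-methoxy-6-[(E)-3-methylbut-1-en-1-yl]-4'-[(triisopropylsilyl)oxy]flavone with C3–CH2–CH[C(CH3)2OH]–O–C2' bridge | COc1cc2oc3c(c(=O)c2c(O)c1/C=C/C(C)C)C[C@@H](C(C)(C)O)Oc1cc(O[Si](C(C)C)(C(C)C)C(C)C)ccc1-3
F3 | step 17 | (S)-5-hydroxy-7-methoxy-6-[(E)-3-methylbut-1-en-1-yl]-4'-[(triisopropylsilyl)oxy]flavone with C3–CH2–CH[C(CH3)=CH2]–O–C2' bridge | COc1cc2oc3c(c(=O)c2c(O)c1/C=C/C(C)C)C[C@@H](C(C)=C)Oc1cc(O[Si](C(C)C)(C(C)C)C(C)C)ccc1-3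
F4 | step 13 | (S)-6-iodo-7-methoxy-5-(methoxymethoxy)-4'-[(triisopropylsilyl)oxy]flavone with C3–CH2–CH[C(CH3)2OH]–O–C2' bridge | COCOc1c(I)c(OC)cc2oc3c(c(=O)c12)C[C@@H](C(C)(C)O)Oc1cc(O[Si](C(C)C)(C(C)C)C(C)C)ccc1-3
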